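The numbers of this flask were set for the occasion; the rest is arithmetic.

A closed stirred flask, two dosed flasks and a flow tank take the same charges through the same four steps.

| flask | first end groups | second end groups | time | remark |
|---|---|---|---|---|
| midnight | 20 mM (fed, over 0.750 h) | 20.0 mM | 1.5 h | a stirred flask in which first end groups is dosed at a steady rate over 0.750 h without added volume, worked up at 1.5 h |
| spring | 20 mM | 20.0 mM |  | a single well-mixed tank run continuously and read at steady state, 1.5 h in it on average |
| summer | 20 mM | 20.0 mM | 1.5 h | everything together in a closed stirred flask, run for 1.5 h |
| autumn | 20 mM | 20.0 mM (fed, over 0.750 h) | 1.5 h | all but second end groups at the start; second end groups goes in evenly over 0.750 h, the run ends at 1.5 h |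

    first end groups + second end groups → links (k1 = 2.75 /M/min)
    first end groups + second end groups → rings, rate k2*[first end groups] as long as [second end groups] is above zero (k2 = 0.00543 /min)
    second end groups → decomposed reagent (k3 = 0.0330 /min)
    second end groups + links → over-reaction product (k4 = 2.20 /M/min)

* order of the set-ups by the share of links in all that became links or rings or over-reaction product, at the outlet or at the end, highest first (midnight / spring / summer / autumn)
* share of links in all that became links or rings or over-reaction product, at the outlet or at the end, midnight
* share of links in all that became links or rings or over-reaction product, at the outlet or at the end, spring
* share of links in all that became links or rings or over-reaction product, at the outlet or at the end, summer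
* share of links in all that became links or rings or over-reaction product, at the outlet or at the end, autumn

- the stated concentrations are those of everything mixed, before any reaction; amounts are the same in each set-up
- the feed brings no volume worth counting
- run time (midnight): 1.5 h

- The link step and the ring step both carry c(first end groups), so it cancels from their rate ratio, which is c(second end groups) over c-cross, the ring constant divided by the link constant: 1.97 mM. Summer starts at a ratio of 10.1, and this drifts down as second end groups, the likely limiting reagent, are used.
- With these two steps alone, summing the ring share down to zero gives rings of c-cross times the natural log of one plus charge over c-cross, 4.76 mM, so a share of links of 76.2% in summer.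
- The weak link is that decomposition and over-reaction also take second end groups; at the start of summer the link step takes them at 1.7 times the rate of decomposition.
- Guessing means of 15.0 mM first end groups and 5.00 mM links, the pseudo-first-order losses of second end groups total 0.0852 /min.
- Dividing the ring rate at that mean by this total gives c-floor, 0.955 mM, the concentration of second end groups at which the ring step consumes them as fast as the other steps together.
- Put in place of c-cross, c-floor gives rings of 2.95 mM. The rest splits by rate into 8.25 mM links formed and 2.20 mM over-reaction product, the remainder going to decomposed reagent. Each over-reaction product costs one link, so the reckoned summer share is 54.0%.

- The forecast gives summer > midnight > autumn > spring, with midnight 53%, spring 36.4%, summer 58.1% and autumn 45.8%. Its grounds: “those groups reach zero at a finite time and everything then stops”. Its summer value stands higher than the reckoned share.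
- The simulation gives summer > midnight > autumn > spring: midnight 52.8%, spring 36.5%, summer 58.7%, autumn 45.4%. Summer ends with rings at 13.7% of the first end groups charged, and c-floor at 0.955 mM had put them at 14.8%, in a few lines of hand work. The reckoned share stands 4.7 percentage points below the simulated one.
- In the neighbour of summer with second end groups charged at 8.0 mM, the same c-floor gives rings at 10.7% of the first end groups charged. The simulation gives 11.6%, with a share of links of 54.1%.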